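The chemist at this flask wanted the right-handed substrate left in an excess of 95 %, so I turned the question round and asked what the given numbers would have to be for a yes.

| flask | left-handed substrate | right-handed substrate | reagent | free catalyst | remark | time |
|---|---|---|---|---|---|---|
| dawn | 0.050 M | 0.050 M | 0.055 M | 0.80 mM | run made earlier |  |
| dusk | 0.050 M | 0.050 M | 0.055 M | 1.8 mM | run made earlier |  |
| flask | 0.050 M | 0.050 M | 0.0550 M | 1.2 mM |  | 12 h |

| run | time / h | right-handed substrate / % | left-handed substrate / % | left-handed product / % |
|---|---|---|---|---|
| dawn | 0.833 | 52.0 | 45.0 | 4.7 |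
| dawn | 1.33 | 49.0 | 44.2 | 6.1 |
| dawn | 2.50 | 47.3 | 39.3 | 11.3 |
| dawn | 5.00 | 46.2 | 30.7 | 16.4 |
| dawn | 10.0 | 45.4 | 20.5 | 22.7 |
| dusk | 0.833 | 47.3 | 42.4 | 7.6 |
| dusk | 2.50 | 46.5 | 30.0 | 17.6 |
| dusk | 4.00 | 44.2 | 24.3 | 24.5 |
| dusk | 6.00 | 45.0 | 18.4 | 29.6 |
| dusk | 10.0 | 44.5 | 12.1 | 28.3 |

(each reading ± 1 percentage point)

* whether the excess of right-handed substrate over left-handed substrate among what is left of the two reaches 95 % by 12 h (no / yes)
* the highest excess of right-handed substrate over left-handed substrate among what is left of the two up to 12 h

1. The dusk run ended with right-handed substrate at 44.5 %, and the dawn run stood close to that. Excess is (right − left)/(right + left), so on that reading the wanted level demanded c(left-handed substrate) of 1.14 % of the total charged.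

2. I treated the fall of left-handed substrate as pseudo-first-order, with a rate proportional to c(free catalyst) as charged. Integrated, ln(charged/remaining) grows in proportion to catalyst times hours. The dawn reading at 5.00 h gave 0.122 /mM/h. I call this the catalyst-time constant: the logarithm of charged over remaining left-handed substrate, per unit of charged catalyst times hours.

3. With that constant the wanted level needed a dose of 31.0 mM·h, but this flask offers 14.4 mM·h, so it needed twice the dose on hand. Put the other way, a yes needed a constant of 0.263 /mM/h, and the readings sagged the wrong way: dusk gave 0.0788 /mM/h at 10.0 h.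

4. The flask's dose lies between the dusk doses at 6.00 h and 10.0 h. Their constants, 0.0926 /mM/h and 0.0788 /mM/h, put my excess at the end between 46.9 % and 54.3 %.

The forecast, made from the same runs, answered no with a top of 51 %, calling the level “far out of reach”. The flask gave no and a top of 52.0 %.

    2 free catalyst ⇌ resting dimer, settled at all times (K = 1800 /M)
    reagent + catalyst intermediate B → free catalyst + right-handed product (k = 120 /M/h)
    reagent + catalyst intermediate A → free catalyst + left-handed product (k = 480 /M/h)
    2 reagent → homo dimer (k = 1.10 /M/h)
    free catalyst + right-handed substrate ⇌ catalyst intermediate B (K = 23.0 /M, k = 320 /M/h)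
    left-handed product ⇌ right-handed product (k = 0.0640 /h)
    free catalyst + left-handed substrate ⇌ catalyst intermediate A (K = 300 /M, k = 570 /M/h)

In this flask 28 % of the charged left-handed substrate stood unbound at 12.0 h, so its constant came to 0.0886 /mM/h, below the dawn value. The main reason for the excess in this flask is the loss of free catalyst and left-handed substrate to catalyst intermediate A, both ways: the simulated run without that step gives −14.7 % at 12 h instead of 52.0 %. The dawn constant, used on the neighbour flask with 4.8 × 10⁻⁴ M of free catalyst, promised 49.5 % of its left-handed substrate left at 12 h, and that flask holds 50 %, with a top of 29.4 %.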